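## Retrosynthetic overview

- Germacrane numbering is used throughout: C1–C10 ring, C11–C13 lactone carbons, C14/C15 methyls. The target is opened at the C8–O ester: Mitsunobu esterification with inversion of a macrocyclic 8α-alcohol by the side-chain acid (two Baylis–Hillman units), then desilylation.
- Key disconnection C7–C8: the β-carbon of a 3-(bromomethyl)butenolide (a lactone homoenolate equivalent, made nucleophilic through its allylchromium) adds intramolecularly to the C8 aldehyde. One step gives the ten-membered ring, C7, C8 and the exo-methylene lactone.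
- The seco-aldehyde comes from ring-closing metathesis of a 2-(bromomethyl)acrylate of the C6 bis-allylic alcohol, itself from an asymmetric Nozaki–Hiyama–Kishi coupling (C5–C6).
- The (4Z)-iodoalkene comes from Duboudin carbomagnesiation of the C3 propargylic alcohol (asymmetric alkynylation); the 1(10)-E olefin from Negishi carboalumination of a but-3-yn-1-ol ether; the epoxide from Shi epoxidation.
- Ring order: oxirane (step 7), butenolide (step 10), ten-membered carbocycle with conversion of the butenolide into the α-methylene-γ-butyrolactone (step 13).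

In steps 4 and 8 the enantiomer of the chiral ligand that gives the drawn configuration is the one used.

## Route

Step 1
Reactants: 1 but-3-yn-1-ol
Product: 2 1-[(but-3-yn-1-yloxy)methyl]-4-methoxybenzene
Conditions: NaH, PMBCl, Bu4NI (cat.), THF, 0 °C → rt
Reagents that add atoms: 4-methoxybenzyl chloride, COc1ccc(CCl)cc1
Why: Williamson etherification of the alkoxide (the alkyne C–H is not deprotonated by one equivalent of NaH) installs a primary-alcohol protecting group that DDQ later removes under neutral conditions.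

Step 2
Reactants: 2 1-[(but-3-yn-1-yloxy)methyl]-4-methoxybenzene
Product: 5 (3E)-6-(4-methoxybenzyloxy)-4-methylhex-3-en-1-ol, via alkenyl(dimethyl)alane 3 (not isolated), via lithium alkenylaluminate 4 (not isolated)
Conditions: Me3Al, Cp2ZrCl2 (20 mol %), CH2Cl2, 0 °C → rt; evaporate; n-BuLi, hexane/THF, −30 °C; ethylene oxide, −30 °C → rt; aq. NH4Cl
Reagents that add atoms: trimethylaluminium, C[Al](C)C; ethylene oxide, C1CO1
Why: Negishi zirconium-catalysed syn-carboalumination fixes the (E)-trisubstituted C1=C10 olefin (C14 methyl on C10), and the derived lithium alanate opens ethylene oxide to add C2–C3.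

Step 3
Reactants: 5 (3E)-6-(4-methoxybenzyloxy)-4-methylhex-3-en-1-ol
Product: 6 (3E)-6-(4-methoxybenzyloxy)-4-methylhex-3-enal
Conditions: Dess–Martin periodinane, pyridine, CH2Cl2, 0 °C → rt; used crude
Reagents that add atoms: none
Why: Dess–Martin oxidation is mild and buffered, so the β,γ-unsaturated aldehyde is obtained without migration of the olefin into conjugation.

Step 4
Reactants: 6 (3E)-6-(4-methoxybenzyloxy)-4-methylhex-3-enal
Product: 8 (3S,5E)-8-(4-methoxybenzyloxy)-6-methyloct-5-en-1-yn-3-ol, via trimethylsilyl alkynol 7 (not isolated)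
Conditions: ethynyltrimethylsilane, Me2Zn, ProPhenol (20 mol %, enantiomer chosen for the 3S product), Ph3PO (40 mol %), PhMe, 4 °C; then K2CO3, MeOH, rt
Reagents that add atoms: ethynyltrimethylsilane, C#C[Si](C)(C)C
Why: Trost ProPhenol dinuclear-zinc alkynylation delivers the alkynylzinc to one aldehyde face under ligand control and so sets C3 (S) under non-basic conditions, and methanolysis then removes the C-silyl group.

Step 5
Reactants: 8 (3S,5E)-8-(4-methoxybenzyloxy)-6-methyloct-5-en-1-yn-3-ol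
Product: 10 (1Z,3S,5E)-1-iodo-8-(4-methoxybenzyloxy)-2,6-dimethylocta-1,5-dien-3-ol, via alkenylmagnesium bromide 9 (not isolated)
Conditions: MeMgBr, CuI (20 mol %), THF, −20 °C → rt; then I2, −40 → 0 °C
Reagents that add atoms: methylmagnesium bromide, C[Mg]Br; iodine, II
Why: Duboudin copper-catalysed anti-carbomagnesiation of the propargylic alkoxide places methyl on C4 and magnesium on C5 cis to the carbinol (five-membered chelate), and iodinolysis with retention gives the (4Z)-iodoalkene.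

Step 6
Reactants: 10 (1Z,3S,5E)-1-iodo-8-(4-methoxybenzyloxy)-2,6-dimethylocta-1,5-dien-3-ol
Product: 11 tert-butyl{[(1Z,3S,5E)-1-iodo-8-(4-methoxybenzyloxy)-2,6-dimethylocta-1,5-dien-3-yl]oxy}dimethylsilane
Conditions: TBSOTf, 2,6-lutidine, CH2Cl2, −78 → 0 °C
Reagents that add atoms: tert-butyldimethylsilyl trifluoromethanesulfonate, CC(C)(C)[Si](C)(C)OS(=O)(=O)C(F)(F)F
Why: Silylation of the secondary allylic alcohol protects C3–OH until the last step and distinguishes it from the C6 and C8 hydroxyls made later.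

Step 7
Reactants: 11 tert-butyl{[(1Z,3S,5E)-1-iodo-8-(4-methoxybenzyloxy)-2,6-dimethylocta-1,5-dien-3-yl]oxy}dimethylsilane
Product: 12 tert-butyl{[(1Z,3S)-1-iodo-4-{(2R,3R)-3-[2-(4-methoxybenzyloxy)ethyl]-3-methyloxiran-2-yl}-2-methylbut-1-en-3-yl]oxy}dimethylsilane
Conditions: D-fructose-derived Shi ketone (30 mol %), KHSO5 (as Oxone, 2KHSO5·KHSO4·K2SO4), K2CO3, Bu4NHSO4 (cat.), MeCN/dimethoxymethane/aq. Na2B4O7 buffer, 0 °C
Reagents that add atoms: potassium peroxymonosulfate, [K+].OOS(=O)(=O)[O-]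
Why: Shi asymmetric epoxidation: the chiral dioxirane attacks the electron-rich (E)-trisubstituted C1=C10 olefin through the spiro transition state to give the (1R,10R)-epoxide, while the iodoalkene is electronically deactivated.

Step 8
Reactants: 12 tert-butyl{[(1Z,3S)-1-iodo-4-{(2R,3R)-3-[2-(4-methoxybenzyloxy)ethyl]-3-methyloxiran-2-yl}-2-methylbut-1-en-3-yl]oxy}dimethylsilane; 13 (2E)-but-2-enal
Product: 14 (2E,4S,5Z,7S)-7-{[tert-butyl(dimethyl)silyl]oxy}-8-{(2R,3R)-3-[2-(4-methoxybenzyloxy)ethyl]-3-methyloxiran-2-yl}-6-methylocta-2,5-dien-4-ol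
Conditions: CrCl2 (4 equiv), NiCl2 (2 mol %), N-[2-(4-isopropyl-4,5-dihydro-1,3-oxazol-2-yl)-6-methylphenyl]methanesulfonamide (4.4 equiv, enantiomer as required for the drawn C6 epimer), Et3N, THF, rt
Reagents that add atoms: none
Why: Asymmetric Nozaki–Hiyama–Kishi coupling: the alkenylchromium (olefin geometry retained) adds 1,2 to the enal inside the chiral sulfonamide complex to set C6, and the minor C6 epimer is a diastereomer removable by chromatography.

Step 9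
Reactants: 14 (2E,4S,5Z,7S)-7-{[tert-butyl(dimethyl)silyl]oxy}-8-{(2R,3R)-3-[2-(4-methoxybenzyloxy)ethyl]-3-methyloxiran-2-yl}-6-methylocta-2,5-dien-4-ol; 15 2-(bromomethyl)prop-2-enoic acid
Product: 17 (2E,4S,5Z,7S)-7-{[tert-butyl(dimethyl)silyl]oxy}-8-{(2R,3R)-3-[2-(4-methoxybenzyloxy)ethyl]-3-methyloxiran-2-yl}-6-methylocta-2,5-dien-4-yl 2-(bromomethyl)prop-2-enoate, via 2-(bromomethyl)prop-2-enoyl chloride 16 (not isolated)
Conditions: 15, (COCl)2, DMF (cat.), CH2Cl2, 0 °C → rt; concentrate; then 14, 2,6-lutidine, CH2Cl2, −20 → 0 °C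
Reagents that add atoms: none
Why: Acylation through the acid chloride with a hindered, non-nucleophilic base esterifies the only free hydroxyl (C6) without displacing the allylic bromide or disturbing C6.

Step 10
Reactants: 17 (2E,4S,5Z,7S)-7-{[tert-butyl(dimethyl)silyl]oxy}-8-{(2R,3R)-3-[2-(4-methoxybenzyloxy)ethyl]-3-methyloxiran-2-yl}-6-methylocta-2,5-dien-4-yl 2-(bromomethyl)prop-2-enoate
Product: 18 (5R)-3-(bromomethyl)-5-[(1Z,3S)-3-{[tert-butyl(dimethyl)silyl]oxy}-4-{(2R,3R)-3-[2-(4-methoxybenzyloxy)ethyl]-3-methyloxiran-2-yl}-2-methylbut-1-en-1-yl]furan-2(5H)-one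
Conditions: second-generation Hoveyda–Grubbs catalyst (10 mol %), PhMe, 80 °C
Reagents that add atoms: none
Why: Ring-closing metathesis: the ruthenium carbene loads on the propenyl group and closes onto the acrylate to give the five-membered butenolide with loss of propene, the hindered trisubstituted C4=C5 olefin staying inert.

Step 11
Reactants: 18 (5R)-3-(bromomethyl)-5-[(1Z,3S)-3-{[tert-butyl(dimethyl)silyl]oxy}-4-{(2R,3R)-3-[2-(4-methoxybenzyloxy)ethyl]-3-methyloxiran-2-yl}-2-methylbut-1-en-1-yl]furan-2(5H)-one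
Product: 19 (5R)-3-(bromomethyl)-5-[(1Z,3S)-3-{[tert-butyl(dimethyl)silyl]oxy}-4-[(2R,3R)-3-(2-hydroxyethyl)-3-methyloxiran-2-yl]-2-methylbut-1-en-1-yl]furan-2(5H)-one
Conditions: DDQ, CH2Cl2/pH 7 buffer, 0 °C → rt
Reagents that add atoms: none
Why: Oxidative cleavage of the 4-methoxybenzyl ether by DDQ is neutral and non-nucleophilic, so the allylic bromide, epoxide, butenolide and silyl ether survive.

Step 12
Reactants: 19 (5R)-3-(bromomethyl)-5-[(1Z,3S)-3-{[tert-butyl(dimethyl)silyl]oxy}-4-[(2R,3R)-3-(2-hydroxyethyl)-3-methyloxiran-2-yl]-2-methylbut-1-en-1-yl]furan-2(5H)-one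
Product: 20 {(2R,3R)-3-[(2S,3Z)-4-[(2R)-4-(bromomethyl)-5-oxo-2,5-dihydrofuran-2-yl]-2-{[tert-butyl(dimethyl)silyl]oxy}-3-methylbut-3-en-1-yl]-2-methyloxiran-2-yl}acetaldehyde
Conditions: Dess–Martin periodinane, pyridine, CH2Cl2, 0 °C; used at once
Reagents that add atoms: none
Why: Dess–Martin oxidation gives the base-sensitive β,γ-epoxy aldehyde without the E1cB epoxide opening that amine-mediated oxidations would risk.

Step 13
Reactants: 20 {(2R,3R)-3-[(2S,3Z)-4-[(2R)-4-(bromomethyl)-5-oxo-2,5-dihydrofuran-2-yl]-2-{[tert-butyl(dimethyl)silyl]oxy}-3-methylbut-3-en-1-yl]-2-methyloxiran-2-yl}acetaldehyde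
Product: 21 (1R,3S,4Z,6R,7R,8S,10R)-3-{[tert-butyl(dimethyl)silyl]oxy}-1,10-epoxy-8-hydroxygermacra-4,11(13)-dien-12,6-olide
Conditions: CrCl2 (8 equiv), THF, 0.002 M, slow addition of 20, rt
Reagents that add atoms: none
Why: Proposed new method: CrCl2 turns the allylic bromide into an allylchromium whose γ-carbon is the butenolide β-carbon C7 (normally an electrophilic Michael position, here a lactone homoenolate equivalent), which attacks the tethered C8 aldehyde through a chair Zimmerman–Traxler transition state anti to the C6 side chain (6,7-trans lactone, 7R) with C9 equatorial (8S, the C8 epimer needed for inversion in step 21) while the double bond shifts to the exo-methylene; the closest known reaction types are the intermolecular chromium- or zinc-mediated γ-allylation of aldehydes by 3-(bromomethyl)furan-2(5H)-ones and chromium-mediated Barbier macrocyclisations to ten-membered germacranolides.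

Step 14
Reactants: 22 {[tert-butyl(dimethyl)silyl]oxy}acetaldehyde; 23 tert-butyl prop-2-enoate
Product: 24 tert-butyl (±)-4-{[tert-butyl(dimethyl)silyl]oxy}-3-hydroxy-2-methylidenebutanoate
Conditions: DABCO, 1,4-dioxane/H2O, rt
Reagents that add atoms: none
Why: Morita–Baylis–Hillman reaction of an activated α-alkoxy aldehyde with the acrylate gives the allylic alcohol, whose stereocentre is removed in the next step.

Step 15
Reactants: 24 tert-butyl (±)-4-{[tert-butyl(dimethyl)silyl]oxy}-3-hydroxy-2-methylidenebutanoate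
Product: 26 tert-butyl (2E)-2-(acetoxymethyl)-4-{[tert-butyl(dimethyl)silyl]oxy}but-2-enoate, via secondary acetate 25 (not isolated)
Conditions: Ac2O, Et3N, DMAP (cat.), CH2Cl2, 0 °C; then DABCO, THF, 65 °C
Reagents that add atoms: acetic anhydride, CC(=O)OC(C)=O
Why: Acetylation followed by DABCO-mediated SN2′/SN2 allylic transposition gives the thermodynamic primary acetate with the β-substituent trans to the ester (E).

Step 16
Reactants: 26 tert-butyl (2E)-2-(acetoxymethyl)-4-{[tert-butyl(dimethyl)silyl]oxy}but-2-enoate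
Product: 28 (2E)-2-(acetoxymethyl)-4-{[tert-butyl(dimethyl)silyl]oxy}but-2-enoic acid, via trimethylsilyl ester 27 (not isolated)
Conditions: TMSOTf, 2,6-lutidine, CH2Cl2, 0 °C; then H2O
Reagents that add atoms: none
Why: Silyl-triflate-mediated tert-butyl ester cleavage (loss of isobutene) under buffered conditions leaves the primary silyl ether and the allylic acetate intact.

Step 17
Reactants: 29 acetaldehyde; 23 tert-butyl prop-2-enoate
Product: 30 tert-butyl (±)-3-hydroxy-2-methylidenebutanoate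
Conditions: DABCO, 1,4-dioxane/H2O, rt, sealed vessel
Reagents that add atoms: none
Why: Morita–Baylis–Hillman reaction provides the four-carbon inner acid unit as its allylic alcohol.

Step 18
Reactants: 30 tert-butyl (±)-3-hydroxy-2-methylidenebutanoate
Product: 31 tert-butyl (2Z)-2-(bromomethyl)but-2-enoate
Conditions: NBS, Me2S, CH2Cl2, 0 °C → rt
Reagents that add atoms: N-bromosuccinimide, O=C1CCC(=O)N1Br
Why: Corey–Kim-type activation of the alcohol and SN2′ attack of bromide gives the rearranged primary allylic bromide with methyl trans to the ester, without acid that would cleave the tert-butyl ester.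

Step 19
Reactants: 28 (2E)-2-(acetoxymethyl)-4-{[tert-butyl(dimethyl)silyl]oxy}but-2-enoic acid; 31 tert-butyl (2Z)-2-(bromomethyl)but-2-enoate
Product: 32 tert-butyl (2E)-2-({[(2E)-2-(acetoxymethyl)-4-{[tert-butyl(dimethyl)silyl]oxy}but-2-enoyl]oxy}methyl)but-2-enoate
Conditions: K2CO3, DMF, 0 °C → rt
Reagents that add atoms: none
Why: SN2 alkylation of the potassium carboxylate by the primary allylic bromide joins the two units with both olefin geometries retained.

Step 20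
Reactants: 32 tert-butyl (2E)-2-({[(2E)-2-(acetoxymethyl)-4-{[tert-butyl(dimethyl)silyl]oxy}but-2-enoyl]oxy}methyl)but-2-enoate
Product: 34 (2E)-2-({[(2E)-2-(acetoxymethyl)-4-{[tert-butyl(dimethyl)silyl]oxy}but-2-enoyl]oxy}methyl)but-2-enoic acid, via trimethylsilyl ester 33 (not isolated)
Conditions: TMSOTf, 2,6-lutidine, CH2Cl2, 0 °C; then H2O
Reagents that add atoms: none
Why: The same silyl-triflate tert-butyl ester cleavage frees the only tert-butyl ester and leaves the two enoate esters, the acetate and the silyl ether untouched.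

Step 21
Reactants: 21 (1R,3S,4Z,6R,7R,8S,10R)-3-{[tert-butyl(dimethyl)silyl]oxy}-1,10-epoxy-8-hydroxygermacra-4,11(13)-dien-12,6-olide; 34 (2E)-2-({[(2E)-2-(acetoxymethyl)-4-{[tert-butyl(dimethyl)silyl]oxy}but-2-enoyl]oxy}methyl)but-2-enoic acid
Product: 35 (1R,3S,4Z,6R,7R,8R,10R)-3-{[tert-butyl(dimethyl)silyl]oxy}-1,10-epoxy-8-{[(2E)-2-({[(2E)-2-(acetoxymethyl)-4-{[tert-butyl(dimethyl)silyl]oxy}but-2-enoyl]oxy}methyl)but-2-enoyl]oxy}germacra-4,11(13)-dien-12,6-olide
Conditions: PPh3, DIAD, PhMe, 0 °C → rt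
Reagents that add atoms: none
Why: Mitsunobu esterification: the carboxylate displaces the oxyphosphonium at C8 by SN2, so the equatorial 8S alcohol becomes the axial 8R ester of the target in the step that also attaches the side chain.

Step 22
Reactants: 35 (1R,3S,4Z,6R,7R,8R,10R)-3-{[tert-butyl(dimethyl)silyl]oxy}-1,10-epoxy-8-{[(2E)-2-({[(2E)-2-(acetoxymethyl)-4-{[tert-butyl(dimethyl)silyl]oxy}but-2-enoyl]oxy}methyl)but-2-enoyl]oxy}germacra-4,11(13)-dien-12,6-olide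
Product: 36 (1R,3S,4Z,6R,7R,8R,10R)-1,10-epoxy-3-hydroxy-8-{[(2E)-2-({[(2E)-2-(acetoxymethyl)-4-hydroxybut-2-enoyl]oxy}methyl)but-2-enoyl]oxy}germacra-4,11(13)-dien-12,6-olide (CNP0193678.1)
Conditions: HF·pyridine, pyridine, THF, 0 °C → rt
Reagents that add atoms: none
Why: Pyridine-buffered fluoride desilylation removes both silyl ethers without opening the epoxide, adding to the α-methylene lactone or cleaving the esters.

## Compound list

1 | but-3-yn-1-ol | C#CCCO | starting material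
2 | 1-[(but-3-yn-1-yloxy)methyl]-4-methoxybenzene | C#CCCOCc1ccc(OC)cc1 | intermediate
3 | [(1E)-4-(4-methoxybenzyloxy)-2-methylbut-1-en-1-yl]dimethylalane | C[Al](C)/C=C(\C)CCOCc1ccc(OC)cc1 | intermediate
4 | lithium butyl[(1E)-4-(4-methoxybenzyloxy)-2-methylbut-1-en-1-yl]dimethylaluminate | [Li+].CCCC[Al-](C)(C)/C=C(\C)CCOCc1ccc(OC)cc1 | intermediate
5 | (3E)-6-(4-methoxybenzyloxy)-4-methylhex-3-en-1-ol | OCC/C=C(\C)CCOCc1ccc(OC)cc1 | intermediate
6 | (3E)-6-(4-methoxybenzyloxy)-4-methylhex-3-enal | O=CC/C=C(\C)CCOCc1ccc(OC)cc1 | intermediate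
7 | (3S,5E)-8-(4-methoxybenzyloxy)-6-methyl-1-(trimethylsilyl)oct-5-en-1-yn-3-ol | C[Si](C)(C)C#C[C@@H](O)C/C=C(\C)CCOCc1ccc(OC)cc1 | intermediate
8 | (3S,5E)-8-(4-methoxybenzyloxy)-6-methyloct-5-en-1-yn-3-ol | C#C[C@@H](O)C/C=C(\C)CCOCc1ccc(OC)cc1 | intermediate
9 | bromo[(1Z,3S,5E)-3-(bromomagnesiooxy)-8-(4-methoxybenzyloxy)-2,6-dimethylocta-1,5-dien-1-yl]magnesium | Br[Mg]/C=C(/C)[C@@H](O[Mg]Br)C/C=C(\C)CCOCc1ccc(OC)cc1 | intermediate
10 | (1Z,3S,5E)-1-iodo-8-(4-methoxybenzyloxy)-2,6-dimethylocta-1,5-dien-3-ol | I/C=C(/C)[C@@H](O)C/C=C(\C)CCOCc1ccc(OC)cc1 | intermediate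
11 | tert-butyl{[(1Z,3S,5E)-1-iodo-8-(4-methoxybenzyloxy)-2,6-dimethylocta-1,5-dien-3-yl]oxy}dimethylsilane | I/C=C(/C)[C@@H](O[Si](C)(C)C(C)(C)C)C/C=C(\C)CCOCc1ccc(OC)cc1 | intermediate
12 | tert-butyl{[(1Z,3S)-1-iodo-4-{(2R,3R)-3-[2-(4-methoxybenzyloxy)ethyl]-3-methyloxiran-2-yl}-2-methylbut-1-en-3-yl]oxy}dimethylsilane | I/C=C(/C)[C@@H](O[Si](C)(C)C(C)(C)C)C[C@H]1O[C@]1(C)CCOCc2ccc(OC)cc2 | intermediate
13 | (2E)-but-2-enal | C/C=C/C=O | starting material
14 | (2E,4S,5Z,7S)-7-{[tert-butyl(dimethyl)silyl]oxy}-8-{(2R,3R)-3-[2-(4-methoxybenzyloxy)ethyl]-3-methyloxiran-2-yl}-6-methylocta-2,5-dien-4-ol | C/C=C/[C@H](O)/C=C(/C)[C@@H](O[Si](C)(C)C(C)(C)C)C[C@H]1O[C@]1(C)CCOCc2ccc(OC)cc2 | intermediate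
15 | 2-(bromomethyl)prop-2-enoic acid | C=C(CBr)C(=O)O | starting material
16 | 2-(bromomethyl)prop-2-enoyl chloride | C=C(CBr)C(=O)Cl | intermediate
17 | (2E,4S,5Z,7S)-7-{[tert-butyl(dimethyl)silyl]oxy}-8-{(2R,3R)-3-[2-(4-methoxybenzyloxy)ethyl]-3-methyloxiran-2-yl}-6-methylocta-2,5-dien-4-yl 2-(bromomethyl)prop-2-enoate | C/C=C/[C@H](OC(=O)C(=C)CBr)/C=C(/C)[C@@H](O[Si](C)(C)C(C)(C)C)C[C@H]1O[C@]1(C)CCOCc2ccc(OC)cc2 | intermediate
18 | (5R)-3-(bromomethyl)-5-[(1Z,3S)-3-{[tert-butyl(dimethyl)silyl]oxy}-4-{(2R,3R)-3-[2-(4-methoxybenzyloxy)ethyl]-3-methyloxiran-2-yl}-2-methylbut-1-en-1-yl]furan-2(5H)-one | O=C1O[C@H](/C=C(/C)[C@@H](O[Si](C)(C)C(C)(C)C)C[C@H]2O[C@]2(C)CCOCc3ccc(OC)cc3)C=C1CBr | intermediate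
19 | (5R)-3-(bromomethyl)-5-[(1Z,3S)-3-{[tert-butyl(dimethyl)silyl]oxy}-4-[(2R,3R)-3-(2-hydroxyethyl)-3-methyloxiran-2-yl]-2-methylbut-1-en-1-yl]furan-2(5H)-one | O=C1O[C@H](/C=C(/C)[C@@H](O[Si](C)(C)C(C)(C)C)C[C@H]2O[C@]2(C)CCO)C=C1CBr | intermediate
20 | {(2R,3R)-3-[(2S,3Z)-4-[(2R)-4-(bromomethyl)-5-oxo-2,5-dihydrofuran-2-yl]-2-{[tert-butyl(dimethyl)silyl]oxy}-3-methylbut-3-en-1-yl]-2-methyloxiran-2-yl}acetaldehyde | O=C1O[C@H](/C=C(/C)[C@@H](O[Si](C)(C)C(C)(C)C)C[C@H]2O[C@]2(C)CC=O)C=C1CBr | intermediate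
21 | (1R,3S,4Z,6R,7R,8S,10R)-3-{[tert-butyl(dimethyl)silyl]oxy}-1,10-epoxy-8-hydroxygermacra-4,11(13)-dien-12,6-olide | C=C1C(=O)O[C@@H]2/C=C(/C)[C@@H](O[Si](C)(C)C(C)(C)C)C[C@H]3O[C@]3(C)C[C@H](O)[C@@H]12 | intermediate
22 | {[tert-butyl(dimethyl)silyl]oxy}acetaldehyde | O=CCO[Si](C)(C)C(C)(C)C | starting material
23 | tert-butyl prop-2-enoate | C=CC(=O)OC(C)(C)C | starting material
24 | tert-butyl (±)-4-{[tert-butyl(dimethyl)silyl]oxy}-3-hydroxy-2-methylidenebutanoate | C=C(C(O)CO[Si](C)(C)C(C)(C)C)C(=O)OC(C)(C)C | intermediate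
25 | tert-butyl (±)-3-acetoxy-4-{[tert-butyl(dimethyl)silyl]oxy}-2-methylidenebutanoate | C=C(C(OC(C)=O)CO[Si](C)(C)C(C)(C)C)C(=O)OC(C)(C)C | intermediate
26 | tert-butyl (2E)-2-(acetoxymethyl)-4-{[tert-butyl(dimethyl)silyl]oxy}but-2-enoate | CC(C)(C)OC(=O)/C(=C/CO[Si](C)(C)C(C)(C)C)COC(C)=O | intermediate
27 | trimethylsilyl (2E)-2-(acetoxymethyl)-4-{[tert-butyl(dimethyl)silyl]oxy}but-2-enoate | C[Si](C)(C)OC(=O)/C(=C/CO[Si](C)(C)C(C)(C)C)COC(C)=O | intermediate
28 | (2E)-2-(acetoxymethyl)-4-{[tert-butyl(dimethyl)silyl]oxy}but-2-enoic acid | OC(=O)/C(=C/CO[Si](C)(C)C(C)(C)C)COC(C)=O | intermediate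
29 | acetaldehyde | CC=O | starting material
30 | tert-butyl (±)-3-hydroxy-2-methylidenebutanoate | CC(O)C(=C)C(=O)OC(C)(C)C | intermediate
31 | tert-butyl (2Z)-2-(bromomethyl)but-2-enoate | CC(C)(C)OC(=O)/C(=C/C)CBr | intermediate
32 | tert-butyl (2E)-2-({[(2E)-2-(acetoxymethyl)-4-{[tert-butyl(dimethyl)silyl]oxy}but-2-enoyl]oxy}methyl)but-2-enoate | CC(C)(C)OC(=O)/C(=C/C)COC(=O)/C(=C/CO[Si](C)(C)C(C)(C)C)COC(C)=O | intermediate
33 | trimethylsilyl (2E)-2-({[(2E)-2-(acetoxymethyl)-4-{[tert-butyl(dimethyl)silyl]oxy}but-2-enoyl]oxy}methyl)but-2-enoate | C[Si](C)(C)OC(=O)/C(=C/C)COC(=O)/C(=C/CO[Si](C)(C)C(C)(C)C)COC(C)=O | intermediate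
34 | (2E)-2-({[(2E)-2-(acetoxymethyl)-4-{[tert-butyl(dimethyl)silyl]oxy}but-2-enoyl]oxy}methyl)but-2-enoic acid | OC(=O)/C(=C/C)COC(=O)/C(=C/CO[Si](C)(C)C(C)(C)C)COC(C)=O | intermediate
35 | (1R,3S,4Z,6R,7R,8R,10R)-3-{[tert-butyl(dimethyl)silyl]oxy}-1,10-epoxy-8-{[(2E)-2-({[(2E)-2-(acetoxymethyl)-4-{[tert-butyl(dimethyl)silyl]oxy}but-2-enoyl]oxy}methyl)but-2-enoyl]oxy}germacra-4,11(13)-dien-12,6-olide | C=C1C(=O)O[C@@H]2/C=C(/C)[C@@H](O[Si](C)(C)C(C)(C)C)C[C@H]3O[C@]3(C)C[C@@H](OC(=O)/C(=C/C)COC(=O)/C(=C/CO[Si](C)(C)C(C)(C)C)COC(C)=O)[C@@H]12 | intermediate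
36 | (1R,3S,4Z,6R,7R,8R,10R)-1,10-epoxy-3-hydroxy-8-{[(2E)-2-({[(2E)-2-(acetoxymethyl)-4-hydroxybut-2-enoyl]oxy}methyl)but-2-enoyl]oxy}germacra-4,11(13)-dien-12,6-olide (CNP0193678.1) | C=C1C(=O)O[C@@H]2/C=C(/C)[C@@H](O)C[C@H]3O[C@]3(C)C[C@@H](OC(=O)/C(=C/C)COC(=O)/C(=C/CO)COC(C)=O)[C@@H]12 | target

## Step count

Total: 22 steps. Longest linear sequence: 15 steps (steps 1–13, 21, 22); the side-chain acid 34 takes 7 steps (14–20) from 22, 23 and 29.

## Steps most likely to fail, with fallbacks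

**Step 13 (chromium-mediated macrocyclisation).** The β,γ-epoxy aldehyde 20 may not survive trivalent chromium Lewis acids, the medium ring may not close, or the 8α-alkoxide may relactonise to the 8,12-olide. The fallback postpones the epoxide. It sets out from 11 (step 7 is skipped) and comes back at 21. Coupling of 11 with 13 under the step-8 conditions gives (2E,4S,5Z,7S,9E)-7-{[tert-butyl(dimethyl)silyl]oxy}-12-(4-methoxybenzyloxy)-6,10-dimethyldodeca-2,5,9-trien-4-ol F1. Acylation as in step 9 gives its 2-(bromomethyl)prop-2-enoate F2, and metathesis as in step 10 gives (5R)-3-(bromomethyl)-5-[(1Z,3S,5E)-3-{[tert-butyl(dimethyl)silyl]oxy}-8-(4-methoxybenzyloxy)-2,6-dimethylocta-1,5-dien-1-yl]furan-2(5H)-one F3. DDQ gives the primary alcohol (5R)-3-(bromomethyl)-5-[(1Z,3S,5E)-3-{[tert-butyl(dimethyl)silyl]oxy}-8-hydroxy-2,6-dimethylocta-1,5-dien-1-yl]furan-2(5H)-one F4, and Dess–Martin oxidation gives (3E,6S,7Z)-8-[(2R)-4-(bromomethyl)-5-oxo-2,5-dihydrofuran-2-yl]-6-{[tert-butyl(dimethyl)silyl]oxy}-3,7-dimethylocta-3,7-dienal F5. CrCl2 at high dilution then closes the more robust olefinic aldehyde to (1(10)E,3S,4Z,6R,7R,8S)-3-{[tert-butyl(dimethyl)silyl]oxy}-8-hydroxygermacra-1(10),4,11(13)-trien-12,6-olide F6. Its strained, electron-rich 1(10)-olefin is epoxidised with mCPBA/NaHCO3 from the exposed outer face (substrate control in place of reagent control) to reach 21.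

**Step 21 (Mitsunobu inversion at hindered C8).** Elimination or lack of reaction at the flanked secondary carbinol is possible; the same fallback also serves if step 13 gives a different C8 ratio. It sets out from 21 and comes back at 35 by redox inversion instead of SN2. Buffered Dess–Martin oxidation gives (1R,3S,4Z,6R,7S,10R)-3-{[tert-butyl(dimethyl)silyl]oxy}-1,10-epoxy-8-oxogermacra-4,11(13)-dien-12,6-olide F7. Luche reduction (NaBH4, CeCl3, MeOH, −78 °C), with hydride from the α-face away from C14 and the C7–C11 bond, gives (1R,3S,4Z,6R,7R,8R,10R)-3-{[tert-butyl(dimethyl)silyl]oxy}-1,10-epoxy-8-hydroxygermacra-4,11(13)-dien-12,6-olide F8. Yamaguchi esterification of F8 with 34 (2,4,6-trichlorobenzoyl chloride, Et3N, DMAP) proceeds with retention and gives 35.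

**Step 8 (asymmetric Nozaki–Hiyama–Kishi coupling).** Diastereocontrol at C6 may be low with this Z-iodide and enal. The fallback reverses the roles of the partners. It sets out from 12 and comes back at 14. Iodine–lithium exchange (t-BuLi, Et2O, −78 °C) and formylation with DMF give (2Z,4S)-4-{[tert-butyl(dimethyl)silyl]oxy}-5-{(2R,3R)-3-[2-(4-methoxybenzyloxy)ethyl]-3-methyloxiran-2-yl}-3-methylpent-2-enal F9. Catalytic asymmetric alkenylzinc addition to F9 then gives 14: (E)-prop-1-enylzinc from propyne, dicyclohexylborane and Et2Zn, with (−)-3-exo-morpholinoisoborneol as ligand.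

## Further compounds

F1 | step 13 | (2E,4S,5Z,7S,9E)-7-{[tert-butyl(dimethyl)silyl]oxy}-12-(4-methoxybenzyloxy)-6,10-dimethyldodeca-2,5,9-trien-4-ol | C/C=C/[C@H](O)/C=C(/C)[C@@H](O[Si](C)(C)C(C)(C)C)C/C=C(\C)CCOCc1ccc(OC)cc1
F2 | step 13 | (2E,4S,5Z,7S,9E)-7-{[tert-butyl(dimethyl)silyl]oxy}-12-(4-methoxybenzyloxy)-6,10-dimethyldodeca-2,5,9-trien-4-yl 2-(bromomethyl)prop-2-enoate | C/C=C/[C@H](OC(=O)C(=C)CBr)/C=C(/C)[C@@H](O[Si](C)(C)C(C)(C)C)C/C=C(\C)CCOCc1ccc(OC)cc1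
F3 | step 13 | (5R)-3-(bromomethyl)-5-[(1Z,3S,5E)-3-{[tert-butyl(dimethyl)silyl]oxy}-8-(4-methoxybenzyloxy)-2,6-dimethylocta-1,5-dien-1-yl]furan-2(5H)-one | O=C1O[C@H](/C=C(/C)[C@@H](O[Si](C)(C)C(C)(C)C)C/C=C(\C)CCOCc2ccc(OC)cc2)C=C1CBr
F4 | step 13 | (5R)-3-(bromomethyl)-5-[(1Z,3S,5E)-3-{[tert-butyl(dimethyl)silyl]oxy}-8-hydroxy-2,6-dimethylocta-1,5-dien-1-yl]furan-2(5H)-one | O=C1O[C@H](/C=C(/C)[C@@H](O[Si](C)(C)C(C)(C)C)C/C=C(\C)CCO)C=C1CBr
F5 | step 13 | (3E,6S,7Z)-8-[(2R)-4-(bromomethyl)-5-oxo-2,5-dihydrofuran-2-yl]-6-{[tert-butyl(dimethyl)silyl]oxy}-3,7-dimethylocta-3,7-dienal | O=C1O[C@H](/C=C(/C)[C@@H](O[Si](C)(C)C(C)(C)C)C/C=C(\C)CC=O)C=C1CBr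
F6 | step 13 | (1(10)E,3S,4Z,6R,7R,8S)-3-{[tert-butyl(dimethyl)silyl]oxy}-8-hydroxygermacra-1(10),4,11(13)-trien-12,6-olide | C=C1C(=O)O[C@@H]2/C=C(/C)[C@@H](O[Si](C)(C)C(C)(C)C)C/C=C(\C)C[C@H](O)[C@@H]12
F7 | step 21 | (1R,3S,4Z,6R,7S,10R)-3-{[tert-butyl(dimethyl)silyl]oxy}-1,10-epoxy-8-oxogermacra-4,11(13)-dien-12,6-olide | C=C1C(=O)O[C@@H]2/C=C(/C)[C@@H](O[Si](C)(C)C(C)(C)C)C[C@H]3O[C@]3(C)CC(=O)[C@@H]12
F8 | step 21 | (1R,3S,4Z,6R,7R,8R,10R)-3-{[tert-butyl(dimethyl)silyl]oxy}-1,10-epoxy-8-hydroxygermacra-4,11(13)-dien-12,6-olide | C=C1C(=O)O[C@@H]2/C=C(/C)[C@@H](O[Si](C)(C)C(C)(C)C)C[C@H]3O[C@]3(C)C[C@@H](O)[C@@H]12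
F9 | step 8 | (2Z,4S)-4-{[tert-butyl(dimethyl)silyl]oxy}-5-{(2R,3R)-3-[2-(4-methoxybenzyloxy)ethyl]-3-methyloxiran-2-yl}-3-methylpent-2-enal | O=C/C=C(/C)[C@@H](O[Si](C)(C)C(C)(C)C)C[C@H]1O[C@]1(C)CCOCc2ccc(OC)cc2
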